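**Retrosynthetic overview**

1. The route rests on the C3(O)–C4(C15)=C5–C6(O) unit of ring A (the ten-membered carbocycle C1–C10): a 1,4-dioxygenated (E)-2-ene whose C6 oxygen is the ring oxygen of ring B (the trans-fused γ-lactone O–C6–C7–C11–C12).
2. Ring B is disconnected at C6–O by allylic transposition to a C3/C4 epoxide, an (E) C5=C6 alkene and a free C12 acid; in the forward direction zerovalent palladium closes ring B last, followed only by C9 desilylation and double acetylation.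
3. Ring A is closed before that, at C5=C6, by intramolecular Julia–Kocienski olefination of a C5 epoxy aldehyde with a C6 tetrazolyl sulfone.
4. The open chain is cut at C9–C10: CrCl2/NiCl2 coupling of a (Z)-vinyl iodide (C1–C5, C10, C14, C15; epoxide from Sharpless epoxidation) with a C9 aldehyde (C6–C9, C11–C13), C9 then being set by oxidation and CBS reduction.
5. C7 and C11 come from one alkylation of a pentenoyl oxazolidinone enolate with a lactate triflate.

Key step: step 24

Remark on the chemistry: germacrane numbering is used throughout (ring C1–C10; C11 on C7 carrying C12 and C13; C14 on C10; C15 on C4). The target SMILES is read as 3S,6S,7S,9R,11R with 1(10)Z and 4E. Compounds marked as starting materials in the compound list are taken as commercially available.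

**Route**

Step 1
Reactants: 1 3-[(tert-butyldimethylsilyl)oxy]propanal; 2 ethyl 2-(triphenyl-λ5-phosphanylidene)propanoate
Product: 3 ethyl (2E)-5-[(tert-butyldimethylsilyl)oxy]-2-methylpent-2-enoate
Conditions: CH2Cl2, rt
Reagents that add atoms: none
Why: Wittig olefination with the stabilised ylide should give the (E)-trisubstituted enoate under thermodynamic control, bringing in C4, C5 and C15.

Step 2
Reactants: 3 ethyl (2E)-5-[(tert-butyldimethylsilyl)oxy]-2-methylpent-2-enoate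
Product: 4 (2E)-5-[(tert-butyldimethylsilyl)oxy]-2-methylpent-2-en-1-ol
Conditions: i-Bu2AlH (2.2 equiv), CH2Cl2, −78 °C; Rochelle salt work-up
Reagents that add atoms: none
Why: 1,2-reduction of the conjugated ester by the aluminium hydride at low temperature should stop cleanly at the allylic alcohol and leave the silyl ether untouched.

Step 3
Reactants: 4 (2E)-5-[(tert-butyldimethylsilyl)oxy]-2-methylpent-2-en-1-ol
Product: 5 [(2S,3S)-3-{2-[(tert-butyldimethylsilyl)oxy]ethyl}-2-methyloxiran-2-yl]methanol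
Conditions: Ti(Oi-Pr)4 (10 mol%), L-(+)-diethyl tartrate (12 mol%), t-BuOOH, 4 Å MS, CH2Cl2, −20 °C
Reagents that add atoms: tert-butyl hydroperoxide, CC(C)(C)OO
Why: Sharpless asymmetric epoxidation with the L-(+)-tartrate ligand is known to give (2S,3S)-epoxy alcohols from (E)-allylic alcohols, so C3 and C4 (both S) are set by the reagent.

Step 4
Reactants: 5 [(2S,3S)-3-{2-[(tert-butyldimethylsilyl)oxy]ethyl}-2-methyloxiran-2-yl]methanol
Product: 6 (2S,3S)-3-{2-[(tert-butyldimethylsilyl)oxy]ethyl}-2-{[(4-methoxybenzyl)oxy]methyl}-2-methyloxirane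
Conditions: NaH, 4-methoxybenzyl chloride, Bu4NI (cat.), THF/DMF, 0 °C to rt
Reagents that add atoms: 4-methoxybenzyl chloride, COc1ccc(CCl)cc1
Why: Williamson etherification of the primary alkoxide should be clean because a Payne rearrangement would require attack at the fully substituted C4.

Step 5
Reactants: 6 (2S,3S)-3-{2-[(tert-butyldimethylsilyl)oxy]ethyl}-2-{[(4-methoxybenzyl)oxy]methyl}-2-methyloxirane
Product: 7 2-[(2S,3S)-3-{[(4-methoxybenzyl)oxy]methyl}-3-methyloxiran-2-yl]ethan-1-ol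
Conditions: Bu4NF, THF, 0 °C to rt
Reagents that add atoms: none
Why: Fluoride-induced cleavage of the Si–O bond frees the C1 alcohol while the benzyl-type ether and the epoxide are inert.

Step 6
Reactants: 7 2-[(2S,3S)-3-{[(4-methoxybenzyl)oxy]methyl}-3-methyloxiran-2-yl]ethan-1-ol
Product: 8 2-[(2S,3S)-3-{[(4-methoxybenzyl)oxy]methyl}-3-methyloxiran-2-yl]acetaldehyde
Conditions: DMP, pyridine, CH2Cl2, 0 °C to rt; crude product used at once
Reagents that add atoms: none
Why: Dess–Martin oxidation in the presence of pyridine is fast and non-basic, which should give the β,γ-epoxy aldehyde without opening of the epoxide through enolisation, provided it is used at once.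

Step 7
Reactants: 8 2-[(2S,3S)-3-{[(4-methoxybenzyl)oxy]methyl}-3-methyloxiran-2-yl]acetaldehyde; 9 ethyltriphenylphosphonium iodide
Product: 11 (2S,3S)-3-[(2Z)-3-iodobut-2-en-1-yl]-2-{[(4-methoxybenzyl)oxy]methyl}-2-methyloxirane, via (1-iodoethyl)triphenylphosphonium iodide 10 (not isolated)
Conditions: 9, n-BuLi, THF, rt; I2, −78 °C; NaN(SiMe3)2, −20 °C; then 8, −78 to −20 °C
Reagents that add atoms: iodine, [I][I]
Why: Stork–Zhao olefination with the α-iodo ylide at low temperature should give the (Z)-iodoalkene (iodine cis to C2) under kinetic control, which fixes the 1(10)Z geometry because C9 later takes the place of iodine with retention.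

Step 8
Reactants: 12 (4R)-4-benzyl-1,3-oxazolidin-2-one; 13 pent-4-enoyl chloride
Product: 14 (4R)-4-benzyl-3-(pent-4-enoyl)-1,3-oxazolidin-2-one
Conditions: n-BuLi, THF, −78 °C; then 13, −78 to 0 °C
Reagents that add atoms: none
Why: N-acylation of the lithiated oxazolidinone by the acid chloride is a standard imide formation.

Step 9
Reactants: 15 tert-butyl (2R)-2-hydroxypropanoate
Product: 16 tert-butyl (2R)-2-{[(trifluoromethyl)sulfonyl]oxy}propanoate
Conditions: Tf2O, 2,6-lutidine, CH2Cl2, −78 to 0 °C; used directly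
Reagents that add atoms: trifluoromethanesulfonic anhydride, O=S(=O)(OS(=O)(=O)C(F)(F)F)C(F)(F)F
Why: O-sulfonylation of the secondary alcohol touches no bond at the stereocentre, so the (R) configuration is kept in an activated form.

Step 10
Reactants: 14 (4R)-4-benzyl-3-(pent-4-enoyl)-1,3-oxazolidin-2-one; 16 tert-butyl (2R)-2-{[(trifluoromethyl)sulfonyl]oxy}propanoate
Product: 17 tert-butyl (2R,3S)-3-{[(4R)-4-benzyl-2-oxo-1,3-oxazolidin-3-yl]carbonyl}-2-methylhex-5-enoate
Conditions: LiN(SiMe3)2, THF, −78 °C; then 16, −78 to −30 °C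
Reagents that add atoms: none
Why: Alkylation of the chelated (Z)-lithium enolate, whose benzyl group shields one face (sets C7 as S), by SN2 displacement of the α-triflyloxy ester with inversion (sets C11 as R) is the known route to 2,3-disubstituted succinates.

Step 11
Reactants: 17 tert-butyl (2R,3S)-3-{[(4R)-4-benzyl-2-oxo-1,3-oxazolidin-3-yl]carbonyl}-2-methylhex-5-enoate
Product: 18 tert-butyl (2R,3S)-3-(hydroxymethyl)-2-methylhex-5-enoate
Conditions: LiBH4, H2O (1 equiv), Et2O, 0 °C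
Reagents that add atoms: none
Why: LiBH4 reduces the activated imide carbonyl chemoselectively (reductive removal of the auxiliary), and the tert-butyl ester is kept because it is neither reduced nor lactonised by the new C6 hydroxyl.

Step 12
Reactants: 18 tert-butyl (2R,3S)-3-(hydroxymethyl)-2-methylhex-5-enoate
Product: 19 tert-butyl (2R,3S)-2-methyl-3-{[(1-phenyl-1H-tetrazol-5-yl)sulfanyl]methyl}hex-5-enoate
Conditions: 1-phenyl-1H-tetrazole-5-thiol, PPh3, DIAD, THF, 0 °C to rt
Reagents that add atoms: 1-phenyl-1H-tetrazole-5-thiol, Sc1nnnn1-c1ccccc1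
Why: Mitsunobu thioetherification at the primary C6 carbinol with the acidic tetrazole thiol proceeds by SN2 and creates no stereocentre.

Step 13
Reactants: 19 tert-butyl (2R,3S)-2-methyl-3-{[(1-phenyl-1H-tetrazol-5-yl)sulfanyl]methyl}hex-5-enoate
Product: 20 tert-butyl (2R,3S)-2-methyl-3-{[(1-phenyl-1H-tetrazol-5-yl)sulfonyl]methyl}hex-5-enoate
Conditions: (NH4)6Mo7O24·4H2O (10 mol%), 30% aq. H2O2, EtOH, 0 °C to rt
Reagents that add atoms: hydrogen peroxide, OO
Why: Molybdate-catalysed peroxide oxidation takes the sulfide to the sulfone and does not epoxidise the unactivated terminal alkene.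

Step 14
Reactants: 20 tert-butyl (2R,3S)-2-methyl-3-{[(1-phenyl-1H-tetrazol-5-yl)sulfonyl]methyl}hex-5-enoate
Product: 22 methyl (2R,3S)-2-methyl-3-{[(1-phenyl-1H-tetrazol-5-yl)sulfonyl]methyl}hex-5-enoate, via free carboxylic acid 21 (not isolated)
Conditions: TFA, CH2Cl2, 0 °C to rt; evaporate; TMSCHN2, PhMe/MeOH, 0 °C
Reagents that add atoms: (trimethylsilyl)diazomethane, C[Si](C)(C)C=[N+]=[N-]
Why: Acidolysis of the tert-butyl ester (loss of 2-methylpropene) and O-methylation of the acid with the diazoalkane exchange the ester, without base at C11, for one that hydroxide can cleave later in the presence of an epoxide and a silyl ether.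

Step 15
Reactants: 22 methyl (2R,3S)-2-methyl-3-{[(1-phenyl-1H-tetrazol-5-yl)sulfonyl]methyl}hex-5-enoate
Product: 23 methyl (2R,3S)-2-methyl-5-oxo-3-{[(1-phenyl-1H-tetrazol-5-yl)sulfonyl]methyl}pentanoate
Conditions: O3, CH2Cl2, −78 °C; then PPh3, −78 °C to rt
Reagents that add atoms: ozone, [O-][O+]=O
Why: Ozonolysis with reductive work-up cleaves the only alkene to the C9 aldehyde, the sulfone and ester being inert to ozone.

Step 16
Reactants: 11 (2S,3S)-3-[(2Z)-3-iodobut-2-en-1-yl]-2-{[(4-methoxybenzyl)oxy]methyl}-2-methyloxirane; 23 methyl (2R,3S)-2-methyl-5-oxo-3-{[(1-phenyl-1H-tetrazol-5-yl)sulfonyl]methyl}pentanoate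
Product: 24 methyl (2R,3S,6Z)-5-hydroxy-2,6-dimethyl-8-[(2S,3S)-3-{[(4-methoxybenzyl)oxy]methyl}-3-methyloxiran-2-yl]-3-{[(1-phenyl-1H-tetrazol-5-yl)sulfonyl]methyl}oct-6-enoate (both C5 epimers, that is both C9 epimers in germacrane numbering)
Conditions: CrCl2 (4 equiv), NiCl2 (2 mol%), DMSO, rt
Reagents that add atoms: none
Why: Nozaki–Hiyama–Kishi coupling (oxidative addition of zerovalent nickel into the C–I bond, transmetalation to trivalent chromium with retention of the Z geometry, addition to the aldehyde) tolerates the ester, sulfone and epoxide and forms the C9–C10 bond, the C9 configuration being left open here and set in steps 17 and 18.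

Step 17
Reactants: 24 methyl (2R,3S,6Z)-5-hydroxy-2,6-dimethyl-8-[(2S,3S)-3-{[(4-methoxybenzyl)oxy]methyl}-3-methyloxiran-2-yl]-3-{[(1-phenyl-1H-tetrazol-5-yl)sulfonyl]methyl}oct-6-enoate
Product: 25 methyl (2R,3S,6Z)-2,6-dimethyl-8-[(2S,3S)-3-{[(4-methoxybenzyl)oxy]methyl}-3-methyloxiran-2-yl]-5-oxo-3-{[(1-phenyl-1H-tetrazol-5-yl)sulfonyl]methyl}oct-6-enoate
Conditions: DMP, pyridine, CH2Cl2, 0 °C to rt
Reagents that add atoms: none
Why: Dess–Martin oxidation of the allylic alcohol converges both C9 epimers on one (Z)-enone under non-basic conditions that should not isomerise the alkene.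

Step 18
Reactants: 25 methyl (2R,3S,6Z)-2,6-dimethyl-8-[(2S,3S)-3-{[(4-methoxybenzyl)oxy]methyl}-3-methyloxiran-2-yl]-5-oxo-3-{[(1-phenyl-1H-tetrazol-5-yl)sulfonyl]methyl}oct-6-enoate
Product: 26 methyl (2R,3S,5R,6Z)-5-hydroxy-2,6-dimethyl-8-[(2S,3S)-3-{[(4-methoxybenzyl)oxy]methyl}-3-methyloxiran-2-yl]-3-{[(1-phenyl-1H-tetrazol-5-yl)sulfonyl]methyl}oct-6-enoate
Conditions: (S)-2-methyl-CBS-oxazaborolidine (0.5 equiv), catecholborane, PhMe, −78 °C
Reagents that add atoms: none
Why: Corey–Bakshi–Shibata reduction, in which the α-methyl alkenyl group acts as the large substituent and the C8 methylene as the small one, should deliver hydride under catalyst control to give the (9R)-alcohol.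

Step 19
Reactants: 26 methyl (2R,3S,5R,6Z)-5-hydroxy-2,6-dimethyl-8-[(2S,3S)-3-{[(4-methoxybenzyl)oxy]methyl}-3-methyloxiran-2-yl]-3-{[(1-phenyl-1H-tetrazol-5-yl)sulfonyl]methyl}oct-6-enoate
Product: 27 methyl (2R,3S,5R,6Z)-5-[(tert-butyldimethylsilyl)oxy]-2,6-dimethyl-8-[(2S,3S)-3-{[(4-methoxybenzyl)oxy]methyl}-3-methyloxiran-2-yl]-3-{[(1-phenyl-1H-tetrazol-5-yl)sulfonyl]methyl}oct-6-enoate
Conditions: TBSCl, imidazole, DMAP (cat.), DMF, rt
Reagents that add atoms: tert-butyldimethylsilyl chloride, CC(C)(C)[Si](C)(C)Cl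
Why: Silylation of the secondary alcohol under mildly basic conditions gives a C9 ether that zerovalent palladium will not ionise in step 24, as an allylic acetate at this position would be.

Step 20
Reactants: 27 methyl (2R,3S,5R,6Z)-5-[(tert-butyldimethylsilyl)oxy]-2,6-dimethyl-8-[(2S,3S)-3-{[(4-methoxybenzyl)oxy]methyl}-3-methyloxiran-2-yl]-3-{[(1-phenyl-1H-tetrazol-5-yl)sulfonyl]methyl}oct-6-enoate
Product: 28 methyl (2R,3S,5R,6Z)-5-[(tert-butyldimethylsilyl)oxy]-8-[(2S,3S)-3-(hydroxymethyl)-3-methyloxiran-2-yl]-2,6-dimethyl-3-{[(1-phenyl-1H-tetrazol-5-yl)sulfonyl]methyl}oct-6-enoate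
Conditions: DDQ, CH2Cl2/pH 7 buffer, 0 °C
Reagents that add atoms: none
Why: Oxidative cleavage of the 4-methoxybenzyl ether by DDQ in buffered wet solvent frees the C5 alcohol without affecting the silyl ether, sulfone or epoxide.

Step 21
Reactants: 28 methyl (2R,3S,5R,6Z)-5-[(tert-butyldimethylsilyl)oxy]-8-[(2S,3S)-3-(hydroxymethyl)-3-methyloxiran-2-yl]-2,6-dimethyl-3-{[(1-phenyl-1H-tetrazol-5-yl)sulfonyl]methyl}oct-6-enoate
Product: 29 methyl (2R,3S,5R,6Z)-5-[(tert-butyldimethylsilyl)oxy]-8-[(2S,3R)-3-formyl-3-methyloxiran-2-yl]-2,6-dimethyl-3-{[(1-phenyl-1H-tetrazol-5-yl)sulfonyl]methyl}oct-6-enoate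
Conditions: DMP, pyridine, CH2Cl2, 0 °C to rt
Reagents that add atoms: none
Why: Dess–Martin oxidation gives the epoxy aldehyde, which cannot epimerise because C4 carries no hydrogen (the descriptor at C4 changes only through the priority rules).

Step 22
Reactants: 29 methyl (2R,3S,5R,6Z)-5-[(tert-butyldimethylsilyl)oxy]-8-[(2S,3R)-3-formyl-3-methyloxiran-2-yl]-2,6-dimethyl-3-{[(1-phenyl-1H-tetrazol-5-yl)sulfonyl]methyl}oct-6-enoate
Product: 30 methyl (3S,4S,7R,9R,11R)-9-[(tert-butyldimethylsilyl)oxy]-3,4-epoxygermacra-1(10)Z,5E-dien-12-oate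
Conditions: KN(SiMe3)2 (1.1 equiv, slow addition), THF, 0.002 M, −78 °C to rt
Reagents that add atoms: none
Why: Intramolecular Julia–Kocienski olefination (deprotonation at C6 of the tetrazolyl sulfone, which is more acidic than the C11–H of the ester, addition to the non-enolisable C5 aldehyde, Smiles transfer of the tetrazole and anti elimination of SO2 and the tetrazolone) should close ring A at high dilution, the open transition state with potassium favouring the anti adduct and hence the (E) C5=C6 alkene.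

Step 23
Reactants: 30 methyl (3S,4S,7R,9R,11R)-9-[(tert-butyldimethylsilyl)oxy]-3,4-epoxygermacra-1(10)Z,5E-dien-12-oate
Product: 31 (3S,4S,7R,9R,11R)-9-[(tert-butyldimethylsilyl)oxy]-3,4-epoxygermacra-1(10)Z,5E-dien-12-oic acid
Conditions: LiOH, THF/MeOH/H2O, 0 °C to rt; then 0.5 M aq. H3PO4 to pH 5 at 0 °C; used at once
Reagents that add atoms: lithium hydroxide, [Li+].[OH-]
Why: Saponification of the methyl ester by hydroxide at or below room temperature should leave the epoxide and silyl ether intact and not epimerise C11, since addition to the ester carbonyl is faster than its enolisation.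

Step 24
Reactants: 31 (3S,4S,7R,9R,11R)-9-[(tert-butyldimethylsilyl)oxy]-3,4-epoxygermacra-1(10)Z,5E-dien-12-oic acid
Product: 32 (3S,6S,7S,9R,11R)-9-[(tert-butyldimethylsilyl)oxy]-3-hydroxygermacra-1(10)Z,4E-dien-12,6-olide
Conditions: Pd(PPh3)4 (10 mol%), degassed THF, 0.01 M, 0 °C to rt
Reagents that add atoms: none
Why: Zerovalent palladium from Pd(PPh3)4 binds the C5=C6 alkene on the face opposite the C4–O bond and ionises that bond with inversion to a syn,syn C4–C5–C6 π-allyl complex of divalent palladium, whose C3 alkoxide is protonated by the C12 acid; the carboxylate then attacks C6 on the face away from the metal (second inversion) and releases the catalyst. The closest known reaction type is the palladium-catalysed 1,4-opening of vinyl epoxides by carboxylic acids (Tsuji–Trost allylic substitution with net syn delivery of the oxygen nucleophile), used here intramolecularly across ring A. Ring B closes by 5-exo attack of the carboxylate oxygen on the allyl terminus C6 and is trans-fused because the C7 configuration holds C11 on the face of C6 that is anti to palladium. The new stereocentre C6 (S) is controlled by the C4 (S) epoxide centre through the double inversion, together with the (E) C5=C6 geometry that places C7 syn on the allyl unit. The step needs attack at C6 and not at C4 (secured by five-membered against seven-membered ring formation and by the fully substituted C4), the (E) C4=C5 alkene (C3 syn on the allyl unit, held by ring A) and untouched C9 and C11 (the C9 silyl ether is not ionised and the medium stays neutral because the acid quenches the alkoxide).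

Step 25
Reactants: 32 (3S,6S,7S,9R,11R)-9-[(tert-butyldimethylsilyl)oxy]-3-hydroxygermacra-1(10)Z,4E-dien-12,6-olide
Product: 33 (3S,6S,7S,9R,11R)-3,9-dihydroxygermacra-1(10)Z,4E-dien-12,6-olide
Conditions: Bu4NF, AcOH (1:1), THF, 0 °C to rt
Reagents that add atoms: none
Why: Fluoride desilylation buffered with acetic acid frees the C9 alcohol without epimerising C11 or inducing acid-promoted transannular cyclisation of the cyclodecadiene.

Step 26
Reactants: 33 (3S,6S,7S,9R,11R)-3,9-dihydroxygermacra-1(10)Z,4E-dien-12,6-olide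
Product: 34 (3S,6S,7S,9R,11R)-3,9-diacetoxygermacra-1(10)Z,4E-dien-12,6-olide
Conditions: Ac2O, pyridine, DMAP (cat.), CH2Cl2, rt
Reagents that add atoms: acetic anhydride, CC(=O)OC(C)=O
Why: DMAP-catalysed acylation converts both secondary allylic alcohols into acetates and gives the target with all five stereocentres unchanged.

**Compound list**

1 | 3-[(tert-butyldimethylsilyl)oxy]propanal | CC(C)(C)[Si](C)(C)OCCC=O | starting material
2 | ethyl 2-(triphenyl-λ5-phosphanylidene)propanoate | CCOC(=O)C(C)=P(c1ccccc1)(c1ccccc1)c1ccccc1 | starting material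
3 | ethyl (2E)-5-[(tert-butyldimethylsilyl)oxy]-2-methylpent-2-enoate | CCOC(=O)/C(C)=C/CCO[Si](C)(C)C(C)(C)C | intermediate
4 | (2E)-5-[(tert-butyldimethylsilyl)oxy]-2-methylpent-2-en-1-ol | OC/C(C)=C/CCO[Si](C)(C)C(C)(C)C | intermediate
5 | [(2S,3S)-3-{2-[(tert-butyldimethylsilyl)oxy]ethyl}-2-methyloxiran-2-yl]methanol | C[C@@]1(CO)O[C@H]1CCO[Si](C)(C)C(C)(C)C | intermediate
6 | (2S,3S)-3-{2-[(tert-butyldimethylsilyl)oxy]ethyl}-2-{[(4-methoxybenzyl)oxy]methyl}-2-methyloxirane | C[C@@]1(COCc2ccc(OC)cc2)O[C@H]1CCO[Si](C)(C)C(C)(C)C | intermediate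
7 | 2-[(2S,3S)-3-{[(4-methoxybenzyl)oxy]methyl}-3-methyloxiran-2-yl]ethan-1-ol | C[C@@]1(COCc2ccc(OC)cc2)O[C@H]1CCO | intermediate
8 | 2-[(2S,3S)-3-{[(4-methoxybenzyl)oxy]methyl}-3-methyloxiran-2-yl]acetaldehyde | C[C@@]1(COCc2ccc(OC)cc2)O[C@H]1CC=O | intermediate
9 | ethyltriphenylphosphonium iodide | CC[P+](c1ccccc1)(c1ccccc1)c1ccccc1.[I-] | starting material
10 | (1-iodoethyl)triphenylphosphonium iodide | CC(I)[P+](c1ccccc1)(c1ccccc1)c1ccccc1.[I-] | intermediate
11 | (2S,3S)-3-[(2Z)-3-iodobut-2-en-1-yl]-2-{[(4-methoxybenzyl)oxy]methyl}-2-methyloxirane | C[C@@]1(COCc2ccc(OC)cc2)O[C@H]1C/C=C(/C)I | intermediate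
12 | (4R)-4-benzyl-1,3-oxazolidin-2-one | O=C1N[C@H](Cc2ccccc2)CO1 | starting material
13 | pent-4-enoyl chloride | C=CCCC(Cl)=O | starting material
14 | (4R)-4-benzyl-3-(pent-4-enoyl)-1,3-oxazolidin-2-one | C=CCCC(=O)N1[C@H](Cc2ccccc2)COC1=O | intermediate
15 | tert-butyl (2R)-2-hydroxypropanoate | C[C@@H](O)C(=O)OC(C)(C)C | starting material
16 | tert-butyl (2R)-2-{[(trifluoromethyl)sulfonyl]oxy}propanoate | C[C@@H](OS(=O)(=O)C(F)(F)F)C(=O)OC(C)(C)C | intermediate
17 | tert-butyl (2R,3S)-3-{[(4R)-4-benzyl-2-oxo-1,3-oxazolidin-3-yl]carbonyl}-2-methylhex-5-enoate | C=CC[C@@H]([C@@H](C)C(=O)OC(C)(C)C)C(=O)N1[C@H](Cc2ccccc2)COC1=O | intermediate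
18 | tert-butyl (2R,3S)-3-(hydroxymethyl)-2-methylhex-5-enoate | C=CC[C@@H]([C@@H](C)C(=O)OC(C)(C)C)CO | intermediate
19 | tert-butyl (2R,3S)-2-methyl-3-{[(1-phenyl-1H-tetrazol-5-yl)sulfanyl]methyl}hex-5-enoate | C=CC[C@@H]([C@@H](C)C(=O)OC(C)(C)C)CSc1nnnn1-c1ccccc1 | intermediate
20 | tert-butyl (2R,3S)-2-methyl-3-{[(1-phenyl-1H-tetrazol-5-yl)sulfonyl]methyl}hex-5-enoate | C=CC[C@@H]([C@@H](C)C(=O)OC(C)(C)C)CS(=O)(=O)c1nnnn1-c1ccccc1 | intermediate
21 | (2R,3S)-2-methyl-3-{[(1-phenyl-1H-tetrazol-5-yl)sulfonyl]methyl}hex-5-enoic acid | C=CC[C@@H]([C@@H](C)C(O)=O)CS(=O)(=O)c1nnnn1-c1ccccc1 | intermediate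
22 | methyl (2R,3S)-2-methyl-3-{[(1-phenyl-1H-tetrazol-5-yl)sulfonyl]methyl}hex-5-enoate | C=CC[C@@H]([C@@H](C)C(=O)OC)CS(=O)(=O)c1nnnn1-c1ccccc1 | intermediate
23 | methyl (2R,3S)-2-methyl-5-oxo-3-{[(1-phenyl-1H-tetrazol-5-yl)sulfonyl]methyl}pentanoate | O=CC[C@@H]([C@@H](C)C(=O)OC)CS(=O)(=O)c1nnnn1-c1ccccc1 | intermediate
24 | methyl (2R,3S,6Z)-5-hydroxy-2,6-dimethyl-8-[(2S,3S)-3-{[(4-methoxybenzyl)oxy]methyl}-3-methyloxiran-2-yl]-3-{[(1-phenyl-1H-tetrazol-5-yl)sulfonyl]methyl}oct-6-enoate (C5 epimers) | C[C@@]1(COCc2ccc(OC)cc2)O[C@H]1C/C=C(/C)C(O)C[C@@H]([C@@H](C)C(=O)OC)CS(=O)(=O)c1nnnn1-c1ccccc1 | intermediate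
25 | methyl (2R,3S,6Z)-2,6-dimethyl-8-[(2S,3S)-3-{[(4-methoxybenzyl)oxy]methyl}-3-methyloxiran-2-yl]-5-oxo-3-{[(1-phenyl-1H-tetrazol-5-yl)sulfonyl]methyl}oct-6-enoate | C[C@@]1(COCc2ccc(OC)cc2)O[C@H]1C/C=C(/C)C(=O)C[C@@H]([C@@H](C)C(=O)OC)CS(=O)(=O)c1nnnn1-c1ccccc1 | intermediate
26 | methyl (2R,3S,5R,6Z)-5-hydroxy-2,6-dimethyl-8-[(2S,3S)-3-{[(4-methoxybenzyl)oxy]methyl}-3-methyloxiran-2-yl]-3-{[(1-phenyl-1H-tetrazol-5-yl)sulfonyl]methyl}oct-6-enoate | C[C@@]1(COCc2ccc(OC)cc2)O[C@H]1C/C=C(/C)[C@H](O)C[C@@H]([C@@H](C)C(=O)OC)CS(=O)(=O)c1nnnn1-c1ccccc1 | intermediate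
27 | methyl (2R,3S,5R,6Z)-5-[(tert-butyldimethylsilyl)oxy]-2,6-dimethyl-8-[(2S,3S)-3-{[(4-methoxybenzyl)oxy]methyl}-3-methyloxiran-2-yl]-3-{[(1-phenyl-1H-tetrazol-5-yl)sulfonyl]methyl}oct-6-enoate | C[C@@]1(COCc2ccc(OC)cc2)O[C@H]1C/C=C(/C)[C@H](O[Si](C)(C)C(C)(C)C)C[C@@H]([C@@H](C)C(=O)OC)CS(=O)(=O)c1nnnn1-c1ccccc1 | intermediate
28 | methyl (2R,3S,5R,6Z)-5-[(tert-butyldimethylsilyl)oxy]-8-[(2S,3S)-3-(hydroxymethyl)-3-methyloxiran-2-yl]-2,6-dimethyl-3-{[(1-phenyl-1H-tetrazol-5-yl)sulfonyl]methyl}oct-6-enoate | C[C@@]1(CO)O[C@H]1C/C=C(/C)[C@H](O[Si](C)(C)C(C)(C)C)C[C@@H]([C@@H](C)C(=O)OC)CS(=O)(=O)c1nnnn1-c1ccccc1 | intermediate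
29 | methyl (2R,3S,5R,6Z)-5-[(tert-butyldimethylsilyl)oxy]-8-[(2S,3R)-3-formyl-3-methyloxiran-2-yl]-2,6-dimethyl-3-{[(1-phenyl-1H-tetrazol-5-yl)sulfonyl]methyl}oct-6-enoate | C[C@@]1(C=O)O[C@H]1C/C=C(/C)[C@H](O[Si](C)(C)C(C)(C)C)C[C@@H]([C@@H](C)C(=O)OC)CS(=O)(=O)c1nnnn1-c1ccccc1 | intermediate
30 | methyl (3S,4S,7R,9R,11R)-9-[(tert-butyldimethylsilyl)oxy]-3,4-epoxygermacra-1(10)Z,5E-dien-12-oate | C[C@@]12O[C@H]1C/C=C(/C)[C@H](O[Si](C)(C)C(C)(C)C)C[C@@H]([C@@H](C)C(=O)OC)/C=C/2 | intermediate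
31 | (3S,4S,7R,9R,11R)-9-[(tert-butyldimethylsilyl)oxy]-3,4-epoxygermacra-1(10)Z,5E-dien-12-oic acid | C[C@@]12O[C@H]1C/C=C(/C)[C@H](O[Si](C)(C)C(C)(C)C)C[C@@H]([C@@H](C)C(O)=O)/C=C/2 | intermediate
32 | (3S,6S,7S,9R,11R)-9-[(tert-butyldimethylsilyl)oxy]-3-hydroxygermacra-1(10)Z,4E-dien-12,6-olide | O[C@H]1C/C=C(/C)[C@H](O[Si](C)(C)C(C)(C)C)C[C@@H]2[C@@H](/C=C/1C)OC(=O)[C@@H]2C | intermediate
33 | (3S,6S,7S,9R,11R)-3,9-dihydroxygermacra-1(10)Z,4E-dien-12,6-olide | O[C@H]1C/C=C(/C)[C@H](O)C[C@@H]2[C@@H](/C=C/1C)OC(=O)[C@@H]2C | intermediate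
34 | (3S,6S,7S,9R,11R)-3,9-diacetoxygermacra-1(10)Z,4E-dien-12,6-olide | CC(=O)O[C@H]1C/C=C(/C)[C@H](OC(C)=O)C[C@@H]2[C@@H](/C=C/1C)OC(=O)[C@@H]2C | target

**Step count**

Total: 26 steps. Longest linear sequence: 18 steps (steps 1–7 and 16–26 from 1; the branch from 12 through steps 8, 10–15 and 16–26 is equally long).

**Steps most likely to fail**

Step 24 (transannular lactonisation). Ring A may not reach a conformer in which the C4–O bond is aligned with the C5=C6 π system while the opposite alkene face is open to the metal. The allyl unit may also twist so that C3 sits anti. Either would stall the ionisation, divert it to β-hydride elimination, or erode the E geometry and the C6 configuration. The fallback separates C6–O bond formation from the allylic transposition and sets out from acid 31. Iodolactonisation (I2, NaHCO3, MeCN, 0 °C) should deliver the carboxylate oxygen to C6 anti to an iodonium ion on C5=C6 and give (3S,4R,5S,6S,7S,9R,11R)-9-[(tert-butyldimethylsilyl)oxy]-3,4-epoxy-5-iodogermacr-1(10)Z-en-12,6-olide F1. A tin hydride chain (Bu3SnH, Et3B/air, PhMe, 0 °C) then generates the C5 radical, whose oxiranylcarbinyl ring opening breaks C4–O, forms the C4=C5 alkene and, after hydrogen transfer to the C3 oxygen, gives 32, where the route is rejoined. Radical conditions are chosen because a C5 organozinc species could also expel the lactone carboxylate.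

Step 22 (ring A closure). The ten-membered closure may be outrun by intermolecular olefination, and strain in the closing transition state may erode the E preference on which step 24 depends. The fallback fixes C5=C6 intermolecularly and closes ring A at C9–C10; it sets out from 11 and 22 and returns at 30.
- DDQ cleavage of the benzyl-type ether of 11 gives [(2S,3S)-3-[(2Z)-3-iodobut-2-en-1-yl]-2-methyloxiran-2-yl]methanol F2, and Dess–Martin oxidation gives (2R,3S)-3-[(2Z)-3-iodobut-2-en-1-yl]-2-methyloxirane-2-carbaldehyde F3.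
- Intermolecular Julia–Kocienski olefination of F3 with sulfone 22 (KN(SiMe3)2, DME, −60 °C) gives methyl (2R,3R)-3-{(E)-2-[(2S,3S)-3-[(2Z)-3-iodobut-2-en-1-yl]-2-methyloxiran-2-yl]ethenyl}-2-methylhex-5-enoate F4.
- Dihydroxylation of the monosubstituted alkene only (OsO4 cat., NMO) and NaIO4 cleavage give methyl (2R,3R)-3-{(E)-2-[(2S,3S)-3-[(2Z)-3-iodobut-2-en-1-yl]-2-methyloxiran-2-yl]ethenyl}-2-methyl-5-oxopentanoate F5.
- Intramolecular Nozaki–Hiyama–Kishi reaction (CrCl2, NiCl2 cat., DMSO/THF, 0.002 M) gives methyl (3S,4S,7R,11R)-3,4-epoxy-9-hydroxygermacra-1(10)Z,5E-dien-12-oate F6 as C9 epimers.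
- Dess–Martin oxidation gives methyl (3S,4S,7R,11R)-3,4-epoxy-9-oxogermacra-1(10)Z,5E-dien-12-oate F7, and reduction as in step 18 gives methyl (3S,4S,7R,9R,11R)-3,4-epoxy-9-hydroxygermacra-1(10)Z,5E-dien-12-oate F8.
- Silylation as in step 19 gives 30.

Step 7 (iodo-olefination). The basic ylide and amide may enolise the β,γ-epoxy aldehyde and open the epoxide by elimination before olefination, and the Z preference may be incomplete. The fallback builds the haloalkene in two non-basic stages and sets out from aldehyde 8. Dibromo-olefination (CBr4, PPh3, 2,6-lutidine, CH2Cl2, 0 °C) gives (2S,3S)-3-(3,3-dibromoprop-2-en-1-yl)-2-{[(4-methoxybenzyl)oxy]methyl}-2-methyloxirane F9. Negishi coupling with MeZnCl and PdCl2(DPEphos) (5 mol%) in THF replaces only the bromine trans to the chain and gives (2S,3S)-3-[(2Z)-3-bromobut-2-en-1-yl]-2-{[(4-methoxybenzyl)oxy]methyl}-2-methyloxirane F10. F10 is used in place of 11 in the CrCl2/NiCl2 coupling with 23, so the route is rejoined at 24.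

Further compounds
F1 | step 24 | (3S,4R,5S,6S,7S,9R,11R)-9-[(tert-butyldimethylsilyl)oxy]-3,4-epoxy-5-iodogermacr-1(10)Z-en-12,6-olide | C[C@@]12O[C@H]1C/C=C(/C)[C@H](O[Si](C)(C)C(C)(C)C)C[C@H]3[C@@H](C)C(=O)O[C@@H]3[C@@H]2I
F2 | step 22 | [(2S,3S)-3-[(2Z)-3-iodobut-2-en-1-yl]-2-methyloxiran-2-yl]methanol | C[C@@]1(CO)O[C@H]1C/C=C(/C)I
F3 | step 22 | (2R,3S)-3-[(2Z)-3-iodobut-2-en-1-yl]-2-methyloxirane-2-carbaldehyde | C[C@@]1(C=O)O[C@H]1C/C=C(/C)I
F4 | step 22 | methyl (2R,3R)-3-{(E)-2-[(2S,3S)-3-[(2Z)-3-iodobut-2-en-1-yl]-2-methyloxiran-2-yl]ethenyl}-2-methylhex-5-enoate | C[C@@]1(/C=C/[C@@H](CC=C)[C@@H](C)C(=O)OC)O[C@H]1C/C=C(/C)I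
F5 | step 22 | methyl (2R,3R)-3-{(E)-2-[(2S,3S)-3-[(2Z)-3-iodobut-2-en-1-yl]-2-methyloxiran-2-yl]ethenyl}-2-methyl-5-oxopentanoate | C[C@@]1(/C=C/[C@@H](CC=O)[C@@H](C)C(=O)OC)O[C@H]1C/C=C(/C)I
F6 | step 22 | methyl (3S,4S,7R,11R)-3,4-epoxy-9-hydroxygermacra-1(10)Z,5E-dien-12-oate (C9 epimers) | C[C@@]12O[C@H]1C/C=C(/C)C(O)C[C@@H]([C@@H](C)C(=O)OC)/C=C/2
F7 | step 22 | methyl (3S,4S,7R,11R)-3,4-epoxy-9-oxogermacra-1(10)Z,5E-dien-12-oate | C[C@@]12O[C@H]1C/C=C(/C)C(=O)C[C@@H]([C@@H](C)C(=O)OC)/C=C/2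
F8 | step 22 | methyl (3S,4S,7R,9R,11R)-3,4-epoxy-9-hydroxygermacra-1(10)Z,5E-dien-12-oate | C[C@@]12O[C@H]1C/C=C(/C)[C@H](O)C[C@@H]([C@@H](C)C(=O)OC)/C=C/2
F9 | step 7 | (2S,3S)-3-(3,3-dibromoprop-2-en-1-yl)-2-{[(4-methoxybenzyl)oxy]methyl}-2-methyloxirane | C[C@@]1(COCc2ccc(OC)cc2)O[C@H]1CC=C(Br)Br
F10 | step 7 | (2S,3S)-3-[(2Z)-3-bromobut-2-en-1-yl]-2-{[(4-methoxybenzyl)oxy]methyl}-2-methyloxirane | C[C@@]1(COCc2ccc(OC)cc2)O[C@H]1C/C=C(/C)Br
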